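The readings stem from a simulated flask with made-up constants, noise included.

Treat the intermediate as the fork of this flask: each molecule of it that is captured, and does not return to substrate, goes to target with first nucleophile or to other capture product with second nucleophile, so the two products grow in the ratio of those two capture rates.

all flasks: substrate 0.42 M; second nucleophile 0.504 M

|  | first nucleophile | protic impurity | remark | time |
|---|---|---|---|---|
| maple | 1.1 M | 8.4 mM | run made earlier |  |
| larch | 1.7 M | 8.4 mM | run made earlier |  |
| alder | 0.756 M | 17 mM | run made earlier |  |
| flask | 0.756 M | 8.40 mM |  | 10 d |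

| run | time / d | other capture product / % | target / % | substrate / % |
|---|---|---|---|---|
| maple | 0.625 | 2.8 | 4.0 | 91.2 |
| maple | 2.08 | 9.9 | 12.8 | 79.3 |
| maple | 4.00 | 13.0 | 22.2 | 64.5 |
| maple | 5.00 | 17.2 | 25.5 | 59.1 |
| maple | 8.00 | 19.2 | 35.0 | 44.4 |
| maple | 10.0 | 21.5 | 40.7 | 35.3 |
| larch | 0.833 | 3.4 | 6.9 | 89.6 |
| larch | 1.25 | 5.4 | 12.9 | 82.9 |
| larch | 2.00 | 6.6 | 16.7 | 76.3 |
| larch | 4.00 | 11.3 | 30.0 | 57.1 |
| larch | 6.00 | 16.0 | 41.7 | 45.9 |
| larch | 10.0 | 18.6 | 52.3 | 28.6 |
| alder | 2.08 | 8.8 | 8.3 | 80.2 |
| alder | 4.00 | 13.9 | 16.7 | 70.8 |
| alder | 6.00 | 18.3 | 21.3 | 59.7 |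
| alder | 8.00 | 22.0 | 25.8 | 53.1 |
| alder | 10.0 | 25.1 | 31.2 | 43.5 |

(each reading ± 1 percentage point)

* ratio of other capture product to target at 6.0 h
* ratio of other capture product to target at 40 h
* ratio of other capture product to target at 10 d
* which of other capture product and target there is more of at 10 d

- the numbers in the tables scatter by 1 percentage point (one standard deviation)
- steps under discussion: substrate <-> intermediate; first nucleophile + intermediate -> target; second nucleophile + intermediate -> other capture product; first nucleophile + protic impurity -> quenched reagent; 2 second nucleophile -> self-condensation product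

Begin my own estimate at 10 d. Take the ratio of other capture product to target, multiply it by the first nucleophile charge less the protic impurity, counted one for one as its step is written, and divide by the second nucleophile charge. Maple gives 1.14, larch 1.19 and alder 1.18. Keep their mean, 1.17, as s, the accumulated selectivity factor at that time.

Now reach the flask by two ways. Scaling maple and larch to its charges gives 0.788, and alder's own reading, from nearly the same recipe, gives 0.804. These agree, so trust a ratio near 0.788 at 10 d, with target ahead.

Carried back to early times, the first way parts from the readings: alder at 2.08 d reads 1.06, above it. So the constant s cheats, and it belongs to its own time. The same reckoning near 2.00 d, with 1 percentage point of scatter on readings as small as 6.6%, averages to 1.52, above s. For the flask that gives me 1.02 at both 6.0 h and 40 h.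

The forecast separates those two times: 1.07, then 0.98, then 0.81 at 10 d, with target ahead. It explains the fall by “second nucleophile loss, through self-condensation and capture, faster than first nucleophile loss”.

The flask gives 1.00, 0.952 and 0.788, with target ahead, 30.9% against 24.4%.

    substrate ⇌ intermediate (K = 0.00330, k = 0.0240 h⁻¹)
    first nucleophile + intermediate → target (k = 1.00 L mol⁻¹ h⁻¹)
    second nucleophile + intermediate → other capture product (k = 1.50 L mol⁻¹ h⁻¹)
    first nucleophile + protic impurity → quenched reagent (k = 5.50 L mol⁻¹ h⁻¹)
    2 second nucleophile → self-condensation product (k = 0.00270 L mol⁻¹ h⁻¹)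

Multiplied through, this flask's final ratio returns s as 1.17, beside the kept 1.17. At 10 d the capture rate to other capture product over that to target, each rate constant times what stands of its nucleophile, is 0.590, below the accumulated ratio. For the forecast's lead to fail, a run must put the ratio above 1, and the neighbour with 0.19 M of first nucleophile does: s predicts 3.25, and it stands at 3.19, with target at 9.07%.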